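Remark on the chemistry: C4 keeps the same spatial arrangement from the annulation product to the target; its descriptor is R in the alkynyl and stannylalkenyl intermediates and S in the target only because the CIP ranking of its carbon substituents changes once the triene is in place.

## Structural features

The target is a 2-acylaminocyclohex-2-en-1-one (ring A: C1 ketone, C2 enamide carbon, C3 =CH, C4 tertiary carbinol, C5 secondary carbinol, C6 methylene). Through nitrogen, C2 carries an (R,E)-2,4-dimethyloct-2-enoyl chain whose single stereocentre is remote from the ring. C4 carries an all-(E) hepta-2,4,6-trienamide whose nitrogen sits on C2 of a 3-hydroxycyclopent-2-en-1-one (ring B, a vinylogous acid). The two ring stereocentres are adjacent, (4S,5R), with the hydroxyls cis, and C4 is quaternary and doubly allylic. Fragile elements are the β-hydroxy ketone C5–OH/C1=O (loss of water to a cross-conjugated dienone), the ionizable tertiary carbinol, the light- and acid-sensitive triene, the two enamides and the acidic enol of ring B. The real difficulty is to set the quaternary C4 and its neighbour C5 in absolute terms on a ring with no other stereocentre to relay from, and to have the C2 nitrogen in place without a late amination. The key step exploits the hidden symmetry around C4: C3 and C5 are both formyl-derived carbons on a quaternary centre and C6–C1–C2(N) is an N-acyl aminoacetone, so ring A is the [3+3] union of a prochiral 2-oxy-2-alkynylmalonaldehyde with the side-chain amide of aminoacetone.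

## Logic of the disconnections

35 ⇒ 26 + 34. The sp2–sp2 single bond between the first and second double bond of the triene, counted from ring A, is cut. This keeps the acidic enol of ring B and the complete triene out of every earlier operation and makes the last step the union of two halves of similar size. The forward step must transfer an (E)-alkenyl group from tin with retention of both alkene geometries under neutral conditions, beside a free cis-diol, two enamides and an acidic enol.

26 ⇒ 25 ⇒ 24. The C–Sn bond of 26 and the two silicon bonds of 24 (C–Si on the alkyne, O–Si at C4) are cut. An alkyne is the slimmest and most robust carrier of the first two chain carbons through hydride reduction, oxidation and amine catalysis, and syn hydrometalation turns it into the (E)-alkenyl metal. The two silyl groups of 24 are matched so that one buffered fluoride treatment removes both; a bulky alkynylsilane would outlast the silyl ether, so the ether could not be kept to the end in any case. 25 and 26 are therefore carried as free diols and 35 needs no final deprotection. The forward steps demand tin delivery to the terminal alkyne carbon without reduction of the enone, and desilylation without β-elimination of the C5 hydroxyl.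

24 ⇒ 14 + 21. The C5–C6 single bond and the C2=C3 double bond are cut, which removes ring A. This takes apart the only ring together with both of its stereocentres and leaves two open-chain pieces, of which 21 is achiral. Ketone, enamide and the whole N-acyl side chain arrive with 14, so no ring amination is needed. In 21 the alkyne terminus is kept small (trimethylsilyl) and the C4 oxygen carries the larger triethylsilyl group, so that the three substituents of C4 differ as much as possible in size and polarity. The forward step must choose one of two enantiotopic formyl groups and one of its faces, make the first bond at the methyl carbon of 14, lose water only across C2–C3, and do so before the amine degrades 21.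

21 ⇒ 20 ⇒ 19 ⇒ 15 + 16. The oxidation level of both terminal carbons is adjusted (dialdehyde from diol from diester), then the O–Si bond at C4 and the bond between C4 and the alkyne are cut. The quaternary carbon then comes from the central carbonyl of 16, and the symmetry of 21 costs nothing. The forward steps demand addition to the ketone and not to the esters, a silyl ether that stays on the tertiary oxygen during hydride reduction, and an oxidation after which 21 meets neither water nor nucleophiles.

14 ⇒ 11 + 12. The amide C–N bond is cut. This separates the chiral acid from a three-carbon aminoketone sold as its stable salt. The forward step must acylate the free amine faster than it condenses with itself.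

11 ⇒ 10 ⇒ 7 + 8. The ester C–O bond and then the C2=C3 double bond of the chain are cut. The trisubstituted (E)-alkene comes from a stabilized ylide, and the only stereocentre is left on a six-carbon alcohol. The forward step must pass through the α-branched aldehyde 9 without epimerization and give the (E)-alkene.

7 ⇒ 6 ⇒ 4 ⇒ 1 + 2. The acyl–nitrogen bond (reductive release), the C–CH3 bond at the stereocentre and the N-acyl bond to the auxiliary are cut. The stereocentre is thereby traced to a recoverable auxiliary and a commodity acid chloride. The alkylation must be face-selective, which the chelated (Z)-enolate 5 provides, and the reduction must not touch the new centre.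

34 ⇒ 29 + 32; 29 ⇒ 28 ⇒ 27; 32 ⇒ 31 ⇒ 30. The amide C–N bond, the C4=C5 bond of the iododiene (one-carbon iodo-olefination of an aldehyde) and the C–N bond at C2 of the cyclopentanedione are cut. Each half then derives from one commercial compound in two operations. The demands are (E)-selectivity in the iodo-olefination, hydrolysis without loss of HI, reduction of the oxime but not of the enolized dione, and N- rather than O-acylation of 32.

## Other disconnections considered

Alternative 1: The cut removes both C–O bonds at C4 and C5 and returns ring A to an arene, benzoic acid A1. In the forward direction a mutant strain lacking the diol dehydrogenase adds dioxygen to the ipso and ortho carbons of A1 on one face and should give the cis-diol acid A2. Its carbinol carbons map onto C4 and C5 with the required absolute and relative configuration, and its carboxyl carbon is the first carbon of the triene.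
- In its favour: both stereocentres arise in one step from a commodity arene, the cis relationship follows from the mechanism, and no chiral reagent or protecting group is needed.
- Against it here: A2 rearomatizes easily by loss of water, and one diene double bond must become the C6 methylene and C1 ketone, the other must receive nitrogen at C2, and the carboxyl group must be turned into the alkenyl chain. A fermentation is also required.
- Structure: A2 supplies C4, C5 and the C4 carbon substituent but no ketone, nitrogen or side chain, whereas 24 carries every ring function.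
- Mechanism: the enzymatic cis-dihydroxylation is the better, since its stereochemical outcome is certain where that of step 10 is not.
- Step economy: the chosen plan is clearly shorter, because it needs no redistribution of oxidation states on the ring.

Alternative 2: The cut is the C5–O bond (retro-oxa-Michael), which returns ring A to the achiral dienone A3. In the forward direction the tertiary hydroxyl of A3 is esterified in situ by an arylboronic acid. Under a cinchona-derived amine–thiourea the remaining B–OH oxygen adds to one of the two enantiotopic enone β-carbons and should give the cyclic boronate A4.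
- In its favour: delivery through the tether makes the cis relationship a matter of geometry, the reaction class is known for 4-substituted dienones of this kind, A3 is two operations from commercial materials, and A4 already holds the C1 ketone, the C2=C3 double bond and the C6 methylene.
- Against it here: the C2 nitrogen is missing and cannot be present beforehand, because a 2-amido group would make the two enone arms different and turn the desymmetrization into a kinetic resolution of a racemate. It must be introduced later by α-halogenation and metal-catalysed amidation on a β-oxygenated ketone that can revert to the achiral dienone under base.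
- Structure: A4 carries both stereocentres but not the nitrogen with its acyl chain, which 24 has.
- Mechanism: the tethered addition is the better for the relative configuration and rests on precedent, which step 10 does not.
- Step economy: the two are about equal up to 25, but the alternative is less convergent because the side chain enters late on a sensitive intermediate. This chemistry is kept as the fallback for step 10.

Alternative 3: The cut is the C3–C4 bond, which opens ring A to the (Z)-iodoalkenyl ynone A5. In the forward direction CrCl2 with catalytic NiCl2 converts the alkenyl iodide into an alkenylchromium species that adds to the ynone carbonyl. Chelation of chromium by the C5 ether oxygen directs the face, and the cyclohexenol A6 should result with C4 set from C5.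
- In its favour: ring and quaternary carbinol form together under neutral conditions, organochromium reagents are highly selective for carbonyl groups, the stereochemical relay is internal, and the silylalkyne is already in place.
- Against it here: A5 needs a long linear synthesis with a (Z)-iodoalkene and two stereocentres, one of which (the C1 silyl ether) is later oxidized away. A ketone is a sluggish acceptor in this coupling and the ynone may be reduced by divalent chromium. After ring closure the C1 oxidation, removal of the 4-methoxybenzyl ether next to an alkyne and the whole C2 amidation still lie ahead.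
- Structure: the step makes one ring bond and one stereocentre, against two bonds and two stereocentres in step 10.
- Mechanism: the chelate-controlled intramolecular addition is at least the equal of step 10 in predictability of the C4/C5 relationship, but it only relays a centre that must be made separately.
- Step economy: it is the longest of the plans.

Key step: step 10

## Steps

Step 1
Reactants: 1 (R)-4-benzyloxazolidin-2-one; 2 hexanoyl chloride
Product: 4 (R)-4-benzyl-3-hexanoyloxazolidin-2-one, via lithium oxazolidinide 3 (not isolated)
Conditions: n-BuLi, THF, −78 °C; then 2, −78 → 0 °C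
Reagents that add atoms: none
Why: N-acylation of the lithiated auxiliary by the acid chloride (loading of an Evans auxiliary); no stereocentre is formed.

Step 2
Reactants: 4 (R)-4-benzyl-3-hexanoyloxazolidin-2-one
Product: 6 (R)-4-benzyl-3-[(R)-2-methylhexanoyl]oxazolidin-2-one, via sodium enolate 5 (not isolated)
Conditions: NaN(SiMe3)2, THF, −78 °C; then MeI, −78 °C
Reagents that add atoms: iodomethane, CI
Why: Evans alkylation: the chelated (Z)-enolate is methylated on the face away from the benzyl group; with the (R)-auxiliary and butyl as the resident chain this should give the (R)-2-methyl centre.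

Step 3
Reactants: 6 (R)-4-benzyl-3-[(R)-2-methylhexanoyl]oxazolidin-2-one
Product: 7 (R)-2-methylhexan-1-ol
Conditions: LiBH4, MeOH (1 equiv), Et2O, 0 °C
Reagents that add atoms: none
Why: Reductive cleavage of the exocyclic imide carbonyl by borohydride; the auxiliary is released intact and the α-centre is not enolized under hydride conditions.

Step 4
Reactants: 7 (R)-2-methylhexan-1-ol; 8 ethyl 2-(triphenyl-λ5-phosphanylidene)propanoate
Product: 10 ethyl (R,E)-2,4-dimethyloct-2-enoate, via (R)-2-methylhexanal 9 (not isolated)
Conditions: PhI(OAc)2, TEMPO (cat.), CH2Cl2, 23 °C; then 8, 23 → 40 °C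
Reagents that add atoms: none
Why: Nitroxyl-catalysed oxidation to the aldehyde and Wittig olefination in the same flask, so that the volatile, epimerizable aldehyde is never isolated; the stabilized α-methyl ylide should give the (E)-trisubstituted enoate.

Step 5
Reactants: 10 ethyl (R,E)-2,4-dimethyloct-2-enoate
Product: 11 (R,E)-2,4-dimethyloct-2-enoic acid
Conditions: LiOH, THF/MeOH/H2O, 40 °C; then 1 M HCl
Reagents that add atoms: lithium hydroxide, [Li+].[OH-]
Why: Saponification; the γ-hydrogen at the stereocentre is not acidic enough to be removed by hydroxide, so configuration and alkene geometry are kept.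

Step 6
Reactants: 11 (R,E)-2,4-dimethyloct-2-enoic acid; 12 aminoacetone hydrochloride
Product: 14 (R,E)-2,4-dimethyl-N-(2-oxopropyl)oct-2-enamide, via benzotriazolyl ester 13 (not isolated)
Conditions: EDC·HCl, HOBt, CH2Cl2, 0 °C; then 12, N-methylmorpholine (slow addition), 0 → 23 °C
Reagents that add atoms: none
Why: Carbodiimide/HOBt amide coupling; the aminoketone is set free slowly in the presence of the preformed active ester, so N-acylation should outrun its self-condensation.

Step 7
Reactants: 15 (trimethylsilyl)acetylene; 16 diethyl ketomalonate
Product: 19 diethyl 2-(triethylsilyloxy)-2-[(trimethylsilyl)ethynyl]malonate, via lithium trimethylsilylacetylide 17 (not isolated), via lithium alkoxide adduct 18 (not isolated)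
Conditions: n-BuLi, THF, −78 °C; then 16, −78 °C; then Et3SiOTf, −78 → 0 °C
Reagents that add atoms: triethylsilyl trifluoromethanesulfonate, CC[Si](CC)(CC)OS(=O)(=O)C(F)(F)F
Why: 1,2-addition of the acetylide to the highly electrophilic central ketone (the esters are untouched at −78 °C), followed by O-silylation of the tertiary lithium alkoxide by the silyl triflate; the product is achiral.

Step 8
Reactants: 19 diethyl 2-(triethylsilyloxy)-2-[(trimethylsilyl)ethynyl]malonate
Product: 20 2-(triethylsilyloxy)-2-[(trimethylsilyl)ethynyl]propane-1,3-diol
Conditions: i-Bu2AlH, CH2Cl2, −78 → 0 °C; aq. potassium sodium tartrate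
Reagents that add atoms: none
Why: Exhaustive hydride reduction of both esters; aluminium alkoxides are poorly nucleophilic, so the silyl group should stay on the tertiary oxygen, and the cold aluminium hydride leaves the silylalkyne alone.

Step 9
Reactants: 20 2-(triethylsilyloxy)-2-[(trimethylsilyl)ethynyl]propane-1,3-diol
Product: 21 2-(triethylsilyloxy)-2-[(trimethylsilyl)ethynyl]propanedial
Conditions: (COCl)2, DMSO, CH2Cl2, −78 °C; Et3N, −78 → −20 °C; pentane, filtration, used at once
Reagents that add atoms: none
Why: Double Swern oxidation of the 1,3-diol; the dialdehyde cannot enolize, and the water-free work-up avoids hydration and loss of a formyl group.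

Step 10
Reactants: 14 (R,E)-2,4-dimethyl-N-(2-oxopropyl)oct-2-enamide; 21 2-(triethylsilyloxy)-2-[(trimethylsilyl)ethynyl]propanedial
Product: 24 (4R,5R)-2-[(R,E)-2,4-dimethyloct-2-enamido]-5-hydroxy-4-(triethylsilyloxy)-4-[(trimethylsilyl)ethynyl]cyclohex-2-en-1-one, via open-chain aldol adduct 22 (not isolated), via cyclic ketol 23 (not isolated)
Conditions: (S)-proline (30 mol %), DMF, 4 °C, slow addition of 21 (1.3 equiv); then 23 °C
Reagents that add atoms: none
Why: Proposed new method: the (S)-proline enamine of the methyl terminus of 14 should add to one formyl group of 21 (intermolecular aldol, C5–C6), the iminium ion so formed should tautomerize to the enamine on the amide side, whose C2 carbon attacks the second formyl group (C2–C3), and loss of water across C2–C3 should give the push–pull enamide 24; the closest known reaction types are the proline-catalysed ketone–aldehyde aldol addition, the Hajos–Parrish cyclization and amine-catalysed [3+3] condensations of acetone derivatives with 1,3-dialdehydes, whose union in a desymmetrizing annulation of a 2,2-disubstituted malonaldehyde is without precedent. The one ring closes in the 6-(enolendo)-exo-trig mode, the mode of the Hajos–Parrish reaction. C5 is controlled by the catalyst: its carboxylic acid hydrogen-bonds the formyl oxygen and exposes the Re face, the sense that gives (R)-β-hydroxy ketones from α-branched aldehydes. C4 is controlled by which formyl group reacts: only one of the two can combine Re-face attack with a Felkin–Anh (or Cornforth) arrangement in which the C4–OSiEt3 bond is anti to the incoming enamine and the slender alkynyl group, not the second formyl group, flanks the trajectory, and that pairing gives the 4,5-cis (4R,5R) product. The step needs group selectivity, regioselectivity in the first C–C bond and site-selective dehydration. The first is secured by the contrast between the bulky, electronegative silyloxy group and the rod-like trimethylsilylethynyl group, the second by the neopentyl-type acceptor, which admits only the unhindered terminal enamine carbon in the intermolecular event, and the third by the acidity of C2–H between ketone and acylamino group, so that water is lost across C2–C3 while the C5 hydroxyl stays. The quaternary C4 excludes enolization of 21 and aromatization of 24.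

Step 11
Reactants: 24 (4R,5R)-2-[(R,E)-2,4-dimethyloct-2-enamido]-5-hydroxy-4-(triethylsilyloxy)-4-[(trimethylsilyl)ethynyl]cyclohex-2-en-1-one
Product: 25 (4R,5R)-2-[(R,E)-2,4-dimethyloct-2-enamido]-4-ethynyl-4,5-dihydroxycyclohex-2-en-1-one
Conditions: Bu4NF, AcOH (1:1), THF, 0 → 23 °C
Reagents that add atoms: none
Why: Fluoride cleaves both the alkynyl C–Si bond and the tertiary triethylsilyl ether; buffering with acetic acid keeps the medium near neutral so that the β-hydroxy ketone should not eliminate, and no stereocentre is touched.

Step 12
Reactants: 25 (4R,5R)-2-[(R,E)-2,4-dimethyloct-2-enamido]-4-ethynyl-4,5-dihydroxycyclohex-2-en-1-one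
Product: 26 (4R,5R)-2-[(R,E)-2,4-dimethyloct-2-enamido]-4,5-dihydroxy-4-[(E)-2-(tributylstannyl)ethenyl]cyclohex-2-en-1-one
Conditions: PdCl2(PPh3)2 (cat.), Bu3SnH (slow addition), THF, 0 °C
Reagents that add atoms: tributyltin hydride, CCCC[SnH](CCCC)CCCC
Why: Palladium-catalysed hydrostannylation is a syn addition of Sn–H to the terminal alkyne; the quaternary propargylic carbinol steers tin to the terminal carbon, which should give the (E)-alkenylstannane, and the alkyne reacts far faster than the hindered enone.

Step 13
Reactants: 27 ethyl (E)-4-oxobut-2-enoate
Product: 28 ethyl (2E,4E)-5-iodopenta-2,4-dienoate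
Conditions: CrCl2, CHI3, THF, 0 °C
Reagents that add atoms: iodoform, IC(I)I
Why: Takai iodo-olefination: the geminal dichromium reagent adds to the aldehyde and anti elimination should give the (E)-iodoalkene; the enoate ester is inert to the organochromium species.

Step 14
Reactants: 28 ethyl (2E,4E)-5-iodopenta-2,4-dienoate
Product: 29 (2E,4E)-5-iodopenta-2,4-dienoic acid
Conditions: LiOH, THF/H2O, 0 → 23 °C, dark; then 1 M HCl
Reagents that add atoms: lithium hydroxide, [Li+].[OH-]
Why: Saponification under mild, cold conditions, at which hydroxide should not eliminate HI from the iododiene.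

Step 15
Reactants: 30 cyclopentane-1,3-dione
Product: 31 2-(hydroxyimino)cyclopentane-1,3-dione
Conditions: NaNO2, aq. HCl, 0 °C
Reagents that add atoms: sodium nitrite, [Na+].[O-]N=O
Why: C-nitrosation of the enolized 1,3-dione at C2, the only nucleophilic carbon, followed by tautomerization to the oxime.

Step 16
Reactants: 31 2-(hydroxyimino)cyclopentane-1,3-dione
Product: 32 2-amino-3-hydroxycyclopent-2-en-1-one hydrochloride
Conditions: H2 (1 atm), Pd/C, HCl, EtOH, 23 °C
Reagents that add atoms: hydrogen chloride, Cl
Why: Catalytic hydrogenation of the oxime to the primary amine, trapped as its hydrochloride so that the α-aminoketone cannot self-condense; the enolized dione resists hydrogenation.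

Step 17
Reactants: 29 (2E,4E)-5-iodopenta-2,4-dienoic acid; 32 2-amino-3-hydroxycyclopent-2-en-1-one hydrochloride
Product: 34 (2E,4E)-N-(2-hydroxy-5-oxocyclopent-1-en-1-yl)-5-iodopenta-2,4-dienamide, via acid chloride 33 (not isolated)
Conditions: (COCl)2, DMF (cat.), CH2Cl2, 0 → 23 °C; evaporation; then 32, Et3N, THF/DMF, 0 → 23 °C, dark
Reagents that add atoms: none
Why: Acylation of the amine by the acid chloride; any enol ester formed at oxygen should pass its acyl group on to nitrogen, the amide being the thermodynamic product.

Step 18
Reactants: 26 (4R,5R)-2-[(R,E)-2,4-dimethyloct-2-enamido]-4,5-dihydroxy-4-[(E)-2-(tributylstannyl)ethenyl]cyclohex-2-en-1-one; 34 (2E,4E)-N-(2-hydroxy-5-oxocyclopent-1-en-1-yl)-5-iodopenta-2,4-dienamide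
Product: 35 (4S,5R)-2-[(R,E)-2,4-dimethyloct-2-enamido]-4,5-dihydroxy-4-[(1E,3E,5E)-7-[(2-hydroxy-5-oxocyclopent-1-en-1-yl)amino]-7-oxohepta-1,3,5-trien-1-yl]cyclohex-2-en-1-one
Conditions: PdCl2(MeCN)2 (cat.), DMF, 23 °C, dark, argon
Reagents that add atoms: none
Why: Stille coupling of an alkenylstannane with an alkenyl iodide proceeds with retention at both sp2 carbons under neutral conditions and tolerates free hydroxyls and amides; it should complete the (E,E,E)-triene without any later deprotection.

## Compound list

1 | (R)-4-benzyloxazolidin-2-one | O=C1N[C@H](Cc2ccccc2)CO1 | starting material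
2 | hexanoyl chloride | CCCCCC(Cl)=O | starting material
3 | lithium (R)-4-benzyl-2-oxooxazolidin-3-ide | [Li+].O=C1[N-][C@H](Cc2ccccc2)CO1 | intermediate
4 | (R)-4-benzyl-3-hexanoyloxazolidin-2-one | CCCCCC(=O)N1[C@H](Cc2ccccc2)COC1=O | intermediate
5 | sodium (Z)-enolate of 4 | [Na+].CCCC/C=C(\[O-])N1[C@H](Cc2ccccc2)COC1=O | intermediate
6 | (R)-4-benzyl-3-[(R)-2-methylhexanoyl]oxazolidin-2-one | CCCC[C@@H](C)C(=O)N1[C@H](Cc2ccccc2)COC1=O | intermediate
7 | (R)-2-methylhexan-1-ol | CCCC[C@@H](C)CO | intermediate
8 | ethyl 2-(triphenyl-λ5-phosphanylidene)propanoate | CCOC(=O)C(C)=P(c1ccccc1)(c1ccccc1)c1ccccc1 | starting material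
9 | (R)-2-methylhexanal | CCCC[C@@H](C)C=O | intermediate
10 | ethyl (R,E)-2,4-dimethyloct-2-enoate | CCCC[C@@H](C)/C=C(\C)C(=O)OCC | intermediate
11 | (R,E)-2,4-dimethyloct-2-enoic acid | CCCC[C@@H](C)/C=C(\C)C(=O)O | intermediate
12 | aminoacetone hydrochloride | CC(=O)CN.Cl | starting material
13 | 1H-benzotriazol-1-yl (R,E)-2,4-dimethyloct-2-enoate | CCCC[C@@H](C)/C=C(\C)C(=O)On1nnc2ccccc12 | intermediate
14 | (R,E)-2,4-dimethyl-N-(2-oxopropyl)oct-2-enamide | CCCC[C@@H](C)/C=C(\C)C(=O)NCC(C)=O | intermediate
15 | (trimethylsilyl)acetylene | C#C[Si](C)(C)C | starting material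
16 | diethyl ketomalonate (diethyl 2-oxopropanedioate) | CCOC(=O)C(=O)C(=O)OCC | starting material
17 | lithium (trimethylsilyl)acetylide | [Li+].[C-]#C[Si](C)(C)C | intermediate
18 | lithium alkoxide of diethyl 2-hydroxy-2-[(trimethylsilyl)ethynyl]malonate | [Li+].CCOC(=O)C([O-])(C#C[Si](C)(C)C)C(=O)OCC | intermediate
19 | diethyl 2-(triethylsilyloxy)-2-[(trimethylsilyl)ethynyl]malonate | CCOC(=O)C(O[Si](CC)(CC)CC)(C#C[Si](C)(C)C)C(=O)OCC | intermediate
20 | 2-(triethylsilyloxy)-2-[(trimethylsilyl)ethynyl]propane-1,3-diol | OCC(O[Si](CC)(CC)CC)(C#C[Si](C)(C)C)CO | intermediate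
21 | 2-(triethylsilyloxy)-2-[(trimethylsilyl)ethynyl]propanedial | O=CC(O[Si](CC)(CC)CC)(C#C[Si](C)(C)C)C=O | intermediate
22 | (R,E)-N-[(4R,5R)-5-formyl-4-hydroxy-2-oxo-5-(triethylsilyloxy)-7-(trimethylsilyl)hept-6-yn-1-yl]-2,4-dimethyloct-2-enamide | CCCC[C@@H](C)/C=C(\C)C(=O)NCC(=O)C[C@@H](O)[C@](O[Si](CC)(CC)CC)(C#C[Si](C)(C)C)C=O | intermediate
23 | (4R,5R)-2-[(R,E)-2,4-dimethyloct-2-enamido]-3,5-dihydroxy-4-(triethylsilyloxy)-4-[(trimethylsilyl)ethynyl]cyclohexan-1-one (C2 and C3 unassigned) | CCCC[C@@H](C)/C=C(\C)C(=O)NC1C(O)[C@@](O[Si](CC)(CC)CC)(C#C[Si](C)(C)C)[C@H](O)CC1=O | intermediate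
24 | (4R,5R)-2-[(R,E)-2,4-dimethyloct-2-enamido]-5-hydroxy-4-(triethylsilyloxy)-4-[(trimethylsilyl)ethynyl]cyclohex-2-en-1-one | CCCC[C@@H](C)/C=C(\C)C(=O)NC1=C[C@@](O[Si](CC)(CC)CC)(C#C[Si](C)(C)C)[C@H](O)CC1=O | intermediate
25 | (4R,5R)-2-[(R,E)-2,4-dimethyloct-2-enamido]-4-ethynyl-4,5-dihydroxycyclohex-2-en-1-one | CCCC[C@@H](C)/C=C(\C)C(=O)NC1=C[C@@](O)(C#C)[C@H](O)CC1=O | intermediate
26 | (4R,5R)-2-[(R,E)-2,4-dimethyloct-2-enamido]-4,5-dihydroxy-4-[(E)-2-(tributylstannyl)ethenyl]cyclohex-2-en-1-one | CCCC[C@@H](C)/C=C(\C)C(=O)NC1=C[C@@](O)(/C=C/[Sn](CCCC)(CCCC)CCCC)[C@H](O)CC1=O | intermediate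
27 | ethyl (E)-4-oxobut-2-enoate | CCOC(=O)/C=C/C=O | starting material
28 | ethyl (2E,4E)-5-iodopenta-2,4-dienoate | CCOC(=O)/C=C/C=C/I | intermediate
29 | (2E,4E)-5-iodopenta-2,4-dienoic acid | OC(=O)/C=C/C=C/I | intermediate
30 | cyclopentane-1,3-dione | O=C1CCC(=O)C1 | starting material
31 | 2-(hydroxyimino)cyclopentane-1,3-dione | ON=C1C(=O)CCC1=O | intermediate
32 | 2-amino-3-hydroxycyclopent-2-en-1-one hydrochloride | NC1=C(O)CCC1=O.Cl | intermediate
33 | (2E,4E)-5-iodopenta-2,4-dienoyl chloride | ClC(=O)/C=C/C=C/I | intermediate
34 | (2E,4E)-N-(2-hydroxy-5-oxocyclopent-1-en-1-yl)-5-iodopenta-2,4-dienamide | I/C=C/C=C/C(=O)NC1=C(O)CCC1=O | intermediate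
35 | (4S,5R)-2-[(R,E)-2,4-dimethyloct-2-enamido]-4,5-dihydroxy-4-[(1E,3E,5E)-7-[(2-hydroxy-5-oxocyclopent-1-en-1-yl)amino]-7-oxohepta-1,3,5-trien-1-yl]cyclohex-2-en-1-one | CCCC[C@@H](C)/C=C(\C)C(=O)NC1=C[C@@](O)(/C=C/C=C/C=C/C(=O)NC2=C(O)CCC2=O)[C@H](O)CC1=O | target

## Step count and least certain steps

Total step count: 18. Longest linear sequence: 10 steps (steps 1–6, 10, 11, 12 and 18).

Step 10 (key step). Four things may go wrong:
- attack of the catalyst nitrogen on a formyl group of 21 followed by C–C cleavage (loss of a formyl group) before the aldol addition;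
- weak discrimination between the two formyl groups, which would appear as a cis/trans mixture at C4/C5;
- first bond formation at C2 instead of C6, which would reverse the sense at C4;
- incomplete dehydration of 23.

The fallback uses known chemistry, sets out from 15 and 11, comes back at 25 and by-passes 19–24. Lithiated 15 is added to 4,4-dimethoxycyclohexa-2,5-dien-1-one to give 4,4-dimethoxy-1-[(trimethylsilyl)ethynyl]cyclohexa-2,5-dien-1-ol F1, and aqueous oxalic acid unmasks 4-hydroxy-4-[(trimethylsilyl)ethynyl]cyclohexa-2,5-dien-1-one F2. Phenylboronic acid and a quinine- or quinidine-derived tertiary amine–thiourea (the pseudo-enantiomer that leads to the 4R,5R series) should effect the tethered oxa-Michael addition to the cyclic phenylboronate of (4R,5R)-4,5-dihydroxy-4-[(trimethylsilyl)ethynyl]cyclohex-2-en-1-one F3, cis by construction. Iodine and pyridine give the cyclic phenylboronate of (4R,5R)-4,5-dihydroxy-2-iodo-4-[(trimethylsilyl)ethynyl]cyclohex-2-en-1-one F4. Copper-catalysed amidation (CuI, N,N′-dimethylethylenediamine, K3PO4, toluene, gentle warming) with (R,E)-2,4-dimethyloct-2-enamide F5, made from 11 through a mixed anhydride and ammonia, gives the cyclic phenylboronate of (4R,5R)-2-[(R,E)-2,4-dimethyloct-2-enamido]-4,5-dihydroxy-4-[(trimethylsilyl)ethynyl]cyclohex-2-en-1-one F6. KHF2 in aqueous methanol then removes the boronate and the alkynylsilane and gives 25.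

Step 6. Self-condensation of the liberated aminoketone may compete with its acylation. The fallback sets out from 11 and comes back at 14: carbodiimide coupling of 11 with (S)-1-aminopropan-2-ol, which cannot self-condense, gives (R,E)-N-[(S)-2-hydroxypropyl]-2,4-dimethyloct-2-enamide F7, and Dess–Martin oxidation of its secondary alcohol gives 14.

Step 11. Fluoride may induce loss of the C5 hydroxyl through the C1 enolate, or the silyl group may migrate to O5 before it is cleaved. The fallback sets out from 24 and comes back at 25 by a non-basic unmasking in two stages: AgNO3-catalysed protodesilylation of the alkynylsilane in aqueous acetone gives (4R,5R)-2-[(R,E)-2,4-dimethyloct-2-enamido]-4-ethynyl-5-hydroxy-4-(triethylsilyloxy)cyclohex-2-en-1-one F8, and HF·pyridine buffered with pyridine in THF then cleaves the silyl ether to give 25.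

Step 18. Protodestannylation of 26 by the acidic enol of 34, homocoupling, or geometric isomerization of the iododiene may lower the amount or purity of the triene. The fallback sets out from 26 and comes back at 35: iododestannylation with I2 gives (4R,5R)-2-[(R,E)-2,4-dimethyloct-2-enamido]-4,5-dihydroxy-4-[(E)-2-iodoethenyl]cyclohex-2-en-1-one F9, which has no acid-labile C–Sn bond. A Heck reaction (Pd(OAc)2, Ag2CO3, DMF) at the terminal CH2 of (E)-N-(2-hydroxy-5-oxocyclopent-1-en-1-yl)penta-2,4-dienamide F10, made from 32 and (E)-penta-2,4-dienoic acid as in step 17, should then give 35 after β-hydride elimination to the (E)-alkene.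

## Further compounds

F1 | step 10 | 4,4-dimethoxy-1-[(trimethylsilyl)ethynyl]cyclohexa-2,5-dien-1-ol | COC1(OC)C=CC(O)(C#C[Si](C)(C)C)C=C1
F2 | step 10 | 4-hydroxy-4-[(trimethylsilyl)ethynyl]cyclohexa-2,5-dien-1-one | O=C1C=CC(O)(C#C[Si](C)(C)C)C=C1
F3 | step 10 | cyclic phenylboronate of (4R,5R)-4,5-dihydroxy-4-[(trimethylsilyl)ethynyl]cyclohex-2-en-1-one | O=C1C=C[C@]2(C#C[Si](C)(C)C)OB(c3ccccc3)O[C@@H]2C1
F4 | step 10 | cyclic phenylboronate of (4R,5R)-4,5-dihydroxy-2-iodo-4-[(trimethylsilyl)ethynyl]cyclohex-2-en-1-one | O=C1C(I)=C[C@]2(C#C[Si](C)(C)C)OB(c3ccccc3)O[C@@H]2C1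
F5 | step 10 | (R,E)-2,4-dimethyloct-2-enamide | CCCC[C@@H](C)/C=C(\C)C(N)=O
F6 | step 10 | cyclic phenylboronate of (4R,5R)-2-[(R,E)-2,4-dimethyloct-2-enamido]-4,5-dihydroxy-4-[(trimethylsilyl)ethynyl]cyclohex-2-en-1-one | CCCC[C@@H](C)/C=C(\C)C(=O)NC1=C[C@]2(C#C[Si](C)(C)C)OB(c3ccccc3)O[C@@H]2CC1=O
F7 | step 6 | (R,E)-N-[(S)-2-hydroxypropyl]-2,4-dimethyloct-2-enamide | CCCC[C@@H](C)/C=C(\C)C(=O)NC[C@H](C)O
F8 | step 11 | (4R,5R)-2-[(R,E)-2,4-dimethyloct-2-enamido]-4-ethynyl-5-hydroxy-4-(triethylsilyloxy)cyclohex-2-en-1-one | CCCC[C@@H](C)/C=C(\C)C(=O)NC1=C[C@@](O[Si](CC)(CC)CC)(C#C)[C@H](O)CC1=O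
F9 | step 18 | (4R,5R)-2-[(R,E)-2,4-dimethyloct-2-enamido]-4,5-dihydroxy-4-[(E)-2-iodoethenyl]cyclohex-2-en-1-one | CCCC[C@@H](C)/C=C(\C)C(=O)NC1=C[C@@](O)(/C=C/I)[C@H](O)CC1=O
F10 | step 18 | (E)-N-(2-hydroxy-5-oxocyclopent-1-en-1-yl)penta-2,4-dienamide | C=C/C=C/C(=O)NC1=C(O)CCC1=O
A1 | alternative 1 | benzoic acid | OC(=O)c1ccccc1
A2 | alternative 1 | (1S,2R)-1,2-dihydroxycyclohexa-3,5-diene-1-carboxylic acid | C1=C[C@@](O)(C(=O)O)[C@H](O)C=C1
A3 | alternative 2 | 4-ethynyl-4-hydroxycyclohexa-2,5-dien-1-one | O=C1C=CC(O)(C#C)C=C1
A4 | alternative 2 | cyclic phenylboronate of (4R,5R)-4-ethynyl-4,5-dihydroxycyclohex-2-en-1-one | O=C1C=C[C@]2(C#C)OB(c3ccccc3)O[C@@H]2C1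
A5 | alternative 3 | (4R,6S,Z)-6-(tert-butyldimethylsilyloxy)-8-iodo-4-[(4-methoxybenzyl)oxy]-1-(triisopropylsilyl)oct-7-en-1-yn-3-one | I/C=C\[C@@H](O[Si](C)(C)C(C)(C)C)C[C@@H](OCc1ccc(OC)cc1)C(=O)C#C[Si](C(C)C)(C(C)C)C(C)C
A6 | alternative 3 | (1R,4S,6R)-4-(tert-butyldimethylsilyloxy)-6-[(4-methoxybenzyl)oxy]-1-[(triisopropylsilyl)ethynyl]cyclohex-2-en-1-ol | O[C@@]1(C#C[Si](C(C)C)(C(C)C)C(C)C)C=C[C@@H](O[Si](C)(C)C(C)(C)C)C[C@H]1OCc2ccc(OC)cc2
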